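## The problem

The target 22 is a 20-membered meta,para-cyclophane with no stereocenter. Ring A is a 1,3,5-trisubstituted monophenol; ring B is a 4-alkylated ring with oxygen on C1, C2 and C6. The two rings are tied together twice: by a diaryl ether oxygen (ring A C3–O–C1 ring B) and by an unbranched saturated chain of twelve methylenes, numbered here C1 (on ring B, para to the ether oxygen) to C12 (on ring A, meta to it). With no stereocenter there is nothing to relay; the only stereochemical element met on the way is alkene geometry, and hydrogenation erases it. The difficulty is connectivity, in two places. First, the ether oxygen of ring B lies between two ortho oxygen substituents, so bonding it to an aromatic carbon of ring A by Cu- or Pd-mediated coupling or by SNAr means arylating a hindered, electron-rich phenol with an unactivated partner. Second, the large ring must be closed through a chain that carries no functional group, so the closing reaction may leave nothing behind but CH2. The free triphenol is electron-rich and prone to oxidation in base and air, so the two ring B hydroxyls stay masked to the last step; the reactive intermediates the plan accepts (a cyclobutenone, a terminal ynol ether) tolerate neither acid nor prolonged heating. The enabling feature is ring A itself: its C–OH, C–OAr and C–alkyl carbons are mutually meta with a CH between each pair, the pattern that a 3-alkylcyclobutenone and an aryloxyacetylene give on benzannulation, so ring A can be grown on an oxygen that ring B already carries.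

## Retrosynthesis

**22 ⇒ 21 (two O–CH3 bonds on ring B).** The last operation unmasks the two ring B hydroxyls. Methyl is preferred to benzyl, which would require building ring B from scratch, and to silyl, which would not survive KH and n-BuLi. It comes with commercial phenol 6 and ignores every reagent used on the way. BBr3 must cleave two aryl methyl ethers and spare the diaryl ether, which it should, since bromide can attack a methyl carbon but not an aromatic one.

**21 ⇒ 20 ⇒ 19 (the C6–C7 bond, by way of a C6=C7 alkene).** The chain has eleven C–C bonds that could be cut. The central one is chosen because both arms then become the same hept-6-enyl group from one bromide, 1. It also puts the new alkene five methylenes from either arene, whereas a cut at C1–C2 or C2–C3 would need styrenyl or allyl arms that isomerize easily. Diene 19 is acyclic. The forward ring-closing metathesis must favour the strain-free 20-membered ring over oligomers; the E/Z outcome is irrelevant because hydrogenation to 21 follows.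

**19 ⇒ 5 + 14 (two C–C bonds of ring A).** Ring A is cut between the C–OH carbon and the CH that lies between the two oxygens, and between the C–OAr carbon and the CH next to the alkyl-bearing carbon. This returns cyclobutenone 5 (four ring carbons) and ethynyl ether 14 (two carbons). The neighbouring cut, the ring A carbon–oxygen bond, would need an Ullmann-type coupling of a 2,6-dimethoxyphenol, the step most likely to fail in this molecule. The benzannulation instead keeps the ring B–O bond intact and forms only C–C bonds. Both precursors are small, and only one of them is aromatic. The forward reaction must deliver one regiochemistry of ketene–alkyne union and leave the two terminal alkenes untouched.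

**14 ⇒ 11 ⇒ 8 + 9 (the O–C(sp) bond).** An oxygen–alkyne bond cannot be made by substitution at sp carbon, so it is made one oxidation level down: phenol 8 and trichloroethylene 9 give the (E)-1,2-dichlorovinyl ether 11, and n-BuLi then takes out HCl and Cl. The alternative, a Cu-catalysed alkynylation of the phenol, would reintroduce a metal-mediated C–O coupling at the hindered oxygen. Here the phenoxide attacks a slender, linear electrophile, so the ortho methoxy groups should matter little.

**8 ⇒ 6 + 1 (bond between ring B C4 and chain C1).** A Negishi coupling of commercial 4-bromo-2,6-dimethoxyphenol 6 with the zinc reagent 7 made from bromide 1 sets the arm in one step. Friedel–Crafts alkylation would not give a linear primary chain. An olefination of syringaldehyde would need a reduction that cannot distinguish the new alkene from the terminal one. The coupling is asked to tolerate the free, hindered OH so that no protecting group is needed.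

**5 ⇒ 2 + 1 (bond between cyclobutenone C3 and chain C12).** The Grignard reagent 3 from the same bromide 1 adds to the carbonyl of the vinylogous ester 2, and acid then transposes the carbonyl. A dichloroketene–alkyne cycloaddition would be the alternative entry to 3-alkylcyclobutenones, but dichloroketene would also attack the terminal alkene and two chlorines would have to be removed.

## Roads not taken

**Alternative 1: Ramberg–Bäcklund contraction.** The cut is C1–C2, next to ring B. The 21-membered sulfone A2 would be α-halogenated in base, closed to an episulfone and stripped of SO2 to give the 20-membered C1=C2 alkene A1, followed by hydrogenation and demethylation.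
- Merits: A2 is reached by S-alkylation of a thiolate at a benzylic halide, one of the most dependable macrocyclisations in cyclophane chemistry, and SO2 loss is irreversible. For closing the ring alone this road is probably more reliable than metathesis at 20 atoms.
- Weak points: three operations (S-alkylation, oxidation, contraction) make one C–C bond. The two arms are unlike (one carbon on ring B, eleven on ring A) and need separate syntheses. The in-situ halogenating, strongly basic medium meets a trioxygenated arene. The hindered diaryl ether is still unsolved.
- Comparison: the chosen plan offers identical arms from bromide 1, a shorter end game (19 to 21 in two steps), and above all an ether oxygen that is never arylated.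

**Alternative 2: TosMIC linchpin at C4.** The cuts are C3–C4 and C4–C5. Tosylmethyl isocyanide would be alkylated twice by diiodide A4 to give the macrocycle A3 (racemic at C4), which would be hydrolysed to ketone A5 and deoxygenated before demethylation.
- Merits: two C–C bonds and the ring in one flask, no transition metal, no alkene that can migrate, and only the second alkylation is a macrocyclisation.
- Weak points: C4 arrives as a carbonyl the target does not have, so hydrolysis and a forcing deoxygenation are added. The arms (three and eight carbons) again differ. Oligomerisation competes as in any closure of this size. The ether problem remains.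
- Comparison: A3 avoids the isomerisation risk of metathesis, a real advantage. The chosen plan leaves only an alkene, which one mild hydrogenation removes.

**Alternative 3: Eglinton diyne closure.** This cuts the same C6–C7 bond as the chosen plan, but by oxidative coupling of bis-alkyne A7 with Cu(OAc)2 in pyridine at high dilution to the 1,3-diyne A6, then exhaustive hydrogenation and demethylation.
- Merits: identical arms from one building block and the same number of end-game steps. Terminal alkynes do not chain-walk, so ring-contracted homologues cannot form. As a ring closure it is at least the equal of metathesis.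
- Weak points: excess copper salt is needed, the rigid four-carbon diyne rod adds some strain and favours cyclic dimers, and the diaryl ether must come from an Ar–O coupling. Terminal alkynes could not accompany the chosen ring A construction, because n-BuLi would deprotonate them and they are themselves partners for vinylketenes.
- Comparison: the chosen plan has nothing better to offer for the closure itself. Its advantage is that alkene arms are inert spectators through KH, n-BuLi and the ketene cascade, which makes the benzannulation solution to the ether possible.

Key step: step 5

Assumption: 3-ethoxycyclobut-2-en-1-one (2) is treated as a purchasable reagent; it is otherwise the one-step (2+2) adduct of ketene and ethoxyacetylene.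

## Route

Step 1
Reactants: 1 7-bromohept-1-ene; 2 3-ethoxycyclobut-2-en-1-one
Product: 5 3-(hept-6-en-1-yl)cyclobut-2-en-1-one, via hept-6-enylmagnesium bromide 3 (not isolated), via 3-ethoxy-1-(hept-6-en-1-yl)cyclobut-2-en-1-ol 4 (not isolated)
Conditions: 1, Mg, THF, rt → 40 °C; then 2, THF, −78 °C; then 1 M aq. HCl, 0 °C → rt
Reagents that add atoms: water, O
Why: Grignard 1,2-addition to the carbonyl of a vinylogous ester followed by acid hydrolysis with allylic transposition (Stork–Danheiser-type sequence), the standard entry to 3-substituted cyclobutenones; the new carbonyl oxygen comes from water and ethanol is lost. The terminal alkene is inert to both stages.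

Step 2
Reactants: 1 7-bromohept-1-ene; 6 4-bromo-2,6-dimethoxyphenol
Product: 8 4-(hept-6-en-1-yl)-2,6-dimethoxyphenol, via hept-6-enylzinc bromide 7 (not isolated)
Conditions: 1, Zn dust, LiCl, THF, 50 °C; then 6, Pd(OAc)2 (2 mol%), SPhos [2-dicyclohexylphosphino-2',6'-dimethoxybiphenyl] (4 mol%), THF, rt, 7 added over 2 h
Reagents that add atoms: none
Why: Negishi sp3–sp2 coupling; the zerovalent palladium–biarylphosphine catalyst inserts into the electron-rich bromide and couples faster than β-hydride elimination. Halophenols with a free OH are known to couple under these conditions when the alkylzinc is fed slowly, because transmetalation outruns protonolysis by the hindered phenol.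

Step 3
Reactants: 8 4-(hept-6-en-1-yl)-2,6-dimethoxyphenol; 9 trichloroethylene
Product: 11 2-{[(E)-1,2-dichloroethenyl]oxy}-5-(hept-6-en-1-yl)-1,3-dimethoxybenzene, via dichloroacetylene 10 (not isolated)
Conditions: KH, THF, 0 °C → rt; then Cl2C=CHCl, −50 °C → rt
Reagents that add atoms: none
Why: Elimination–addition O-vinylation: base takes HCl from trichloroethylene, the potassium phenoxide adds anti to the dichloroacetylene formed, and the vinyl anion is protonated by more trichloroethylene, giving the (E)-1,2-dichlorovinyl ether. The electrophile is a linear sp carbon, so the two ortho methoxy groups that hinder aryl–oxygen coupling should not interfere.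

Step 4
Reactants: 11 2-{[(E)-1,2-dichloroethenyl]oxy}-5-(hept-6-en-1-yl)-1,3-dimethoxybenzene
Product: 14 2-(ethynyloxy)-5-(hept-6-en-1-yl)-1,3-dimethoxybenzene, via chloroethynyl ether 12 (not isolated), via lithium aryloxyacetylide 13 (not isolated)
Conditions: n-BuLi (2.3 equiv), THF, −78 → −40 °C; then H2O, −78 °C → rt; rapid filtration through basic alumina
Reagents that add atoms: none
Why: Dehydrochlorination of the dichlorovinyl ether by the first equivalent of n-BuLi and chlorine–lithium exchange by the second give the lithium ynolate ether, which is protonated to the terminal ynol ether (the established dichlorovinyl ether route to alkynyl ethers). At −78 °C ring lithiation and attack on the remote alkene should not compete.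

Step 5
Reactants: 5 3-(hept-6-en-1-yl)cyclobut-2-en-1-one; 14 2-(ethynyloxy)-5-(hept-6-en-1-yl)-1,3-dimethoxybenzene
Product: 19 3-[4-(hept-6-en-1-yl)-2,6-dimethoxyphenoxy]-5-(hept-6-en-1-yl)phenol, via vinylketene 15 (not isolated), via 4-vinylcyclobutenone 16 (not isolated), via dienylketene 17 (not isolated), via cyclohexa-2,4-dienone 18 (not isolated)
Conditions: 5 (1.2 equiv), toluene (0.3 M), 80 °C then 110 °C, Ar, sealed tube
Reagents that add atoms: none
Why: Danheiser benzannulation: at 80 °C cyclobutenone 5 opens by four-electron electrocyclic cleavage of its C1–C4 bond to vinylketene 15, whose ketene C=C adds (2+2) to the electron-rich triple bond of 14 to give 4-vinylcyclobutenone 16. A second four-electron opening gives dienylketene 17, and ring A then closes by a six-electron electrocyclization between the ketene carbon and the terminal methylene (a pericyclic closure, not an ionic one) to cyclohexa-2,4-dienone 18, which tautomerizes irreversibly to phenol 19. The closest known reaction type is the benzannulation of 3-alkylcyclobutenones with alkoxy- and silyloxyacetylenes to 5-alkylresorcinol monoethers; an aryl ethynyl ether is a further member of the same ynol ether class. The selectivity that matters is the regiochemistry of the ketene–alkyne cycloaddition: the nucleophilic CH terminus of 14 bonds to the electrophilic ketene carbonyl carbon, which places OAr meta to OH and the former cyclobutenone 3-substituent meta to both. The two ortho methoxy groups should twist the aryl ring out of conjugation with the ether oxygen, leaving its lone pair to the triple bond, so that 14 keeps much of the nucleophilicity of an alkyl ynol ether. Having no β-hydrogen on the oxygen substituent, 14 cannot fragment to a ketene by the retro-ene path that limits alkyl ynol ethers on heating. The unactivated terminal alkenes are poor ketenophiles and stay spectators, and no stereocenter is formed.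

Step 6
Reactants: 19 3-[4-(hept-6-en-1-yl)-2,6-dimethoxyphenoxy]-5-(hept-6-en-1-yl)phenol
Product: 20 20-membered macrocyclic alkene: 5-hydroxy-1,3-phenylene (ring A) and 2,6-dimethoxy-1,4-phenylene (ring B) joined by the ether oxygen (ring A C3 to ring B C1) and by a –(CH2)5–CH=CH–(CH2)5– bridge (ring B C4 to ring A C1; C6=C7, E/Z mixture)
Conditions: RuCl2(H2IMes)(PCy3)(=CHPh) (second-generation Grubbs catalyst, 10 mol%), 1,4-benzoquinone (20 mol%), CH2Cl2 (1 mM), 40 °C, slow addition of 19
Reagents that add atoms: none
Why: Ring-closing olefin metathesis of two unhindered terminal alkenes, driven by loss of ethene; high dilution favours the strain-free 20-membered ring over oligomers. Benzoquinone suppresses ruthenium hydride chain-walking, and free phenols are tolerated by this catalyst.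

Step 7
Reactants: 20 macrocyclic C6=C7 alkene (E/Z mixture)
Product: 21 saturated macrocycle: ring A (5-hydroxy-1,3-phenylene) and ring B (2,6-dimethoxy-1,4-phenylene) joined by the ether oxygen and a –(CH2)12– bridge
Conditions: H2 (1 atm), Pd/C (10 wt% Pd on carbon), EtOAc, rt
Reagents that add atoms: none
Why: Heterogeneous catalytic hydrogenation of an unhindered disubstituted alkene; both geometric isomers converge on one product. The diaryl ether and aryl methyl ethers are stable under these mild conditions.

Step 8
Reactants: 21 saturated macrocyclic dimethyl ether
Product: 22 target CNP0314249.0: ring A (5-hydroxy-1,3-phenylene) and ring B (2,6-dihydroxy-1,4-phenylene) joined by the ether oxygen (ring A C3 to ring B C1) and a –(CH2)12– bridge (ring B C4 to ring A C1)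
Conditions: BBr3 (4 equiv), CH2Cl2, −78 °C → rt; then H2O, 0 °C
Reagents that add atoms: none
Why: Lewis acid-mediated aryl methyl ether cleavage: boron coordinates the methoxy oxygen and bromide attacks the methyl carbon in an SN2 step. The diaryl ether offers no sp3 carbon for that attack and should survive, and the oxidation-prone triphenol appears only at the end.

## Compound list

1 | 7-bromohept-1-ene | C=CCCCCCBr | starting material
2 | 3-ethoxycyclobut-2-en-1-one | CCOC1=CC(=O)C1 | starting material
3 | hept-6-enylmagnesium bromide | C=CCCCCC[Mg]Br | intermediate (not isolated)
4 | 3-ethoxy-1-(hept-6-en-1-yl)cyclobut-2-en-1-ol (racemic) | CCOC1=CC(O)(CCCCCC=C)C1 | intermediate (not isolated)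
5 | 3-(hept-6-en-1-yl)cyclobut-2-en-1-one | O=C1CC(CCCCCC=C)=C1 | intermediate
6 | 4-bromo-2,6-dimethoxyphenol | COc1cc(Br)cc(OC)c1O | starting material
7 | hept-6-enylzinc bromide | C=CCCCCC[Zn]Br | intermediate (not isolated)
8 | 4-(hept-6-en-1-yl)-2,6-dimethoxyphenol | C=CCCCCCc1cc(OC)c(O)c(OC)c1 | intermediate
9 | trichloroethylene | ClC=C(Cl)Cl | starting material
10 | dichloroacetylene | ClC#CCl | intermediate (not isolated)
11 | 2-{[(E)-1,2-dichloroethenyl]oxy}-5-(hept-6-en-1-yl)-1,3-dimethoxybenzene | C=CCCCCCc1cc(OC)c(O/C(Cl)=C\Cl)c(OC)c1 | intermediate
12 | 2-[(chloroethynyl)oxy]-5-(hept-6-en-1-yl)-1,3-dimethoxybenzene | ClC#COc1c(OC)cc(CCCCCC=C)cc1OC | intermediate (not isolated)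
13 | {[4-(hept-6-en-1-yl)-2,6-dimethoxyphenoxy]ethynyl}lithium | [Li]C#COc1c(OC)cc(CCCCCC=C)cc1OC | intermediate (not isolated)
14 | 2-(ethynyloxy)-5-(hept-6-en-1-yl)-1,3-dimethoxybenzene | C#COc1c(OC)cc(CCCCCC=C)cc1OC | intermediate
15 | 3-methylidenedeca-1,9-dien-1-one (vinylketene) | O=C=CC(=C)CCCCCC=C | intermediate (not isolated)
16 | 3-[4-(hept-6-en-1-yl)-2,6-dimethoxyphenoxy]-4-(nona-1,8-dien-2-yl)cyclobut-2-en-1-one (racemic) | O=C1C=C(Oc2c(OC)cc(CCCCCC=C)cc2OC)C1C(=C)CCCCCC=C | intermediate (not isolated)
17 | (3E)-3-[4-(hept-6-en-1-yl)-2,6-dimethoxyphenoxy]-5-methylidenedodeca-1,3,11-trien-1-one (dienylketene) | O=C=C/C(Oc1c(OC)cc(CCCCCC=C)cc1OC)=C\C(=C)CCCCCC=C | intermediate (not isolated)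
18 | 3-[4-(hept-6-en-1-yl)-2,6-dimethoxyphenoxy]-5-(hept-6-en-1-yl)cyclohexa-2,4-dien-1-one | O=C1C=C(Oc2c(OC)cc(CCCCCC=C)cc2OC)C=C(CCCCCC=C)C1 | intermediate (not isolated)
19 | 3-[4-(hept-6-en-1-yl)-2,6-dimethoxyphenoxy]-5-(hept-6-en-1-yl)phenol | Oc1cc(CCCCCC=C)cc(c1)Oc1c(OC)cc(CCCCCC=C)cc1OC | intermediate
20 | macrocyclic C6=C7 alkene, ring B dimethyl ether (E/Z mixture, geometry left open) | Oc1cc2cc(c1)Oc1c(OC)cc(cc1OC)CCCCCC=CCCCCC2 | intermediate
21 | saturated macrocycle, ring B dimethyl ether | Oc1cc2cc(c1)Oc1c(OC)cc(cc1OC)CCCCCCCCCCCC2 | intermediate
22 | CNP0314249.0, macrocyclic diaryl ether triol | Oc1cc2cc(c1)Oc1c(O)cc(cc1O)CCCCCCCCCCCC2 | target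

## Step count and least certain steps

Total: 8 steps. Longest linear sequence: 7 steps (6 → 8 → 11 → 14 → 19 → 20 → 21 → 22); the cyclobutenone branch adds one step.

**Step 5 (key step).**
- Risk: an aryloxy group donates less than an alkoxy group, so capture of vinylketene 15 by 14 may be slow. Ketene 15 could then dimerize or acylate the product phenol, and the terminal ynol ether could oligomerize on heating.
- Within the plan, portionwise addition of 5 and a brief K2CO3/MeOH treatment of the crude product (to cleave any aryl ester) would be tried first.
- Fallback: abandon the construction of ring A and make the ether bond by Ullmann coupling. It sets out from 8 (with zinc reagent 7) and rejoins the route at 22.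
  - Zinc reagent 7 would be coupled once with commercial 1,3-dibromo-5-methoxybenzene (Pd(OAc)2/SPhos, THF) to give 1-bromo-3-(hept-6-en-1-yl)-5-methoxybenzene F1.
  - CuI, picolinic acid and K3PO4 in DMSO at 100 °C would join F1 to phenol 8, giving 1-(hept-6-en-1-yl)-3-[4-(hept-6-en-1-yl)-2,6-dimethoxyphenoxy]-5-methoxybenzene F2.
  - Ring-closing metathesis with RuCl2(H2IMes)(PCy3)(=CHPh) would give the macrocyclic C6=C7 alkene trimethyl ether F3, and hydrogenation over Pd/C the saturated macrocyclic trimethyl ether F4.
  - BBr3 would remove all three methyl groups to give 22.
  - This is the hindered coupling the main plan is designed to avoid, so lower efficiency is expected, but every step is of a known type.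

**Step 4.**
- Risk: loss of the terminal ynol ether during isolation, by hydration on acidic surfaces or oligomerization on concentration, and incomplete chlorine–lithium exchange.
- Fallback: from 11, the acetylide 13 is generated as before but quenched with Me3SiCl to give trimethyl{[4-(hept-6-en-1-yl)-2,6-dimethoxyphenoxy]ethynyl}silane F5, which can be purified and stored. Catalytic K2CO3 in MeOH/THF at 0 °C removes silicon, and the fallback returns to the route at 14, used directly in step 5.

**Step 2.**
- Risk: protonolysis of the alkylzinc by the free phenol, and slow oxidative addition into the very electron-rich bromide once it is present as a zinc phenoxide, leading to reduction in place of coupling.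
- Fallback: from 6, NaH and chloromethyl methyl ether give 5-bromo-1,3-dimethoxy-2-(methoxymethoxy)benzene F6. The same Negishi coupling with 7 gives 5-(hept-6-en-1-yl)-1,3-dimethoxy-2-(methoxymethoxy)benzene F7. HCl in MeOH removes the acetal and returns to the route at 8.

**Step 6.**
- Risk: intermolecular metathesis to oligomers, and alkene migration before closure, which would excise propene and give ring-contracted homologues that cannot be separated after hydrogenation.
- Fallback: close the same C6–C7 bond by carbonyl coupling. From 19, Lemieux–Johnson cleavage (K2OsO4·2H2O cat., NaIO4, 2,6-lutidine, dioxane/H2O) gives 6-{4-[3-hydroxy-5-(6-oxohexyl)phenoxy]-3,5-dimethoxyphenyl}hexanal F8. Intramolecular McMurry coupling (TiCl4, Zn, pyridine, THF, reflux, slow addition) returns to the route at 20.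

## Further compounds

F1 | step 5 | 1-bromo-3-(hept-6-en-1-yl)-5-methoxybenzene | COc1cc(Br)cc(CCCCCC=C)c1
F2 | step 5 | 1-(hept-6-en-1-yl)-3-[4-(hept-6-en-1-yl)-2,6-dimethoxyphenoxy]-5-methoxybenzene | COc1cc(CCCCCC=C)cc(c1)Oc1c(OC)cc(CCCCCC=C)cc1OC
F3 | step 5 | macrocyclic C6=C7 alkene, trimethyl ether (E/Z mixture) | COc1cc2cc(c1)Oc1c(OC)cc(cc1OC)CCCCCC=CCCCCC2
F4 | step 5 | saturated macrocycle, trimethyl ether | COc1cc2cc(c1)Oc1c(OC)cc(cc1OC)CCCCCCCCCCCC2
F5 | step 4 | trimethyl{[4-(hept-6-en-1-yl)-2,6-dimethoxyphenoxy]ethynyl}silane | C[Si](C)(C)C#COc1c(OC)cc(CCCCCC=C)cc1OC
F6 | step 2 | 5-bromo-1,3-dimethoxy-2-(methoxymethoxy)benzene | COCOc1c(OC)cc(Br)cc1OC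
F7 | step 2 | 5-(hept-6-en-1-yl)-1,3-dimethoxy-2-(methoxymethoxy)benzene | COCOc1c(OC)cc(CCCCCC=C)cc1OC
F8 | step 6 | 6-{4-[3-hydroxy-5-(6-oxohexyl)phenoxy]-3,5-dimethoxyphenyl}hexanal | Oc1cc(CCCCCC=O)cc(c1)Oc1c(OC)cc(CCCCCC=O)cc1OC
A1 | alternative 1 | macrocyclic C1=C2 alkene, trimethyl ether (E drawn) | COc1cc2cc(c1)Oc1c(OC)cc(cc1OC)/C=C/CCCCCCCCCC2
A2 | alternative 1 | 21-membered macrocyclic sulfone, trimethyl ether | COc1cc2cc(c1)Oc1c(OC)cc(cc1OC)CS(=O)(=O)CCCCCCCCCCC2
A3 | alternative 2 | macrocyclic C4 tosyl isocyanide, trimethyl ether (racemic at C4) | COc1cc2cc(c1)Oc1c(OC)cc(cc1OC)CCCC(S(=O)(=O)c1ccc(C)cc1)([N+]#[C-])CCCCCCCC2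
A4 | alternative 2 | 1-(8-iodooctyl)-3-[4-(3-iodopropyl)-2,6-dimethoxyphenoxy]-5-methoxybenzene | COc1cc(CCCCCCCCI)cc(c1)Oc1c(OC)cc(CCCI)cc1OC
A5 | alternative 2 | macrocyclic C4 ketone, trimethyl ether | COc1cc2cc(c1)Oc1c(OC)cc(cc1OC)CCCC(=O)CCCCCCCC2
A6 | alternative 3 | macrocyclic C5,C7 1,3-diyne, trimethyl ether | COc1cc2cc(c1)Oc1c(OC)cc(cc1OC)CCCCC#CC#CCCCC2
A7 | alternative 3 | 1-(hex-5-yn-1-yl)-3-[4-(hex-5-yn-1-yl)-2,6-dimethoxyphenoxy]-5-methoxybenzene | COc1cc(CCCCC#C)cc(c1)Oc1c(OC)cc(CCCCC#C)cc1OC
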